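**Retrosynthetic overview**
1. Target ⇐ ketone 41 by α-methylenation at C16 and desilylation. The C6 acetate comes from Baeyer–Villiger oxidation of a C5–CH2–C(O)CH3 side chain.
2. Ring A (C1–C5, C10) closes last. A C1/C10 spiro-oxirane is opened by titanocene to the tertiary C10 radical, which adds 6-exo to an enone (C5–C10 bond). This sets the spiro quaternary C10 and C5 and frees the C1 hydroxyl.
3. Enabling feature: C10 of the δ-lactone ring has an oxygenated neighbour C1, so C1/C10 can be an oxirane, a masked tertiary radical. C5 carries CH2OAc, the Baeyer–Villiger image of CH2C(O)CH3, so C5 can be an enone β-carbon. C9, O1 and C6 are all equatorial on ring A, and only the H9 face of C10 is open.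
4. Ring order: δ-lactone (Ireland–Claisen, lactonisation) → ring C (ring-closing metathesis) → ring D (5-exo radical closure C16–C13) → ring A.
5. Building blocks: 2,2-dimethylpent-4-enal, O-TBS propargyl alcohol, acrolein, pent-4-enoic acid, ethyl vinyl ether/PhSeCl.

Key step: step 19

Remark: atoms are numbered as in ent-kaurane. C8 in 19–24 and C15 in 31–40 are carried as epimer mixtures, because C8 is re-set in step 15 and C15 is oxidised in step 23.

**Step 1**
Reactants: 1 2,2-dimethylpent-4-enal
Product: 2 3,3-dimethylhexa-1,5-diene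
Conditions: Ph3PCH3Br, KOtBu, THF, 0 °C to rt
Reagents that add atoms: methyltriphenylphosphonium bromide, C[P+](c1ccccc1)(c1ccccc1)c1ccccc1.[Br-]
Why: Wittig methylenation of a non-enolisable aldehyde; the neopentyl vinyl group is a base- and radical-stable mask of the later C5 aldehyde, and no stereocentre forms.

**Step 2**
Reactants: 2 3,3-dimethylhexa-1,5-diene
Product: 4 4,4-dimethylhex-5-en-1-ol, via trialkylborane 3 (not isolated)
Conditions: Sia2BH (from BH3·THF and 2-methylbut-2-ene), THF, 0 °C; then NaOH, H2O2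
Reagents that add atoms: hydrogen peroxide, OO; disiamylborane, CC(C)C(C)BC(C)C(C)C (its atoms stay only in 3)
Why: Hydroboration–oxidation with a bulky dialkylborane should select the allyl terminus over the neopentyl vinyl group on steric grounds; no stereocentre forms.

**Step 3**
Reactants: 4 4,4-dimethylhex-5-en-1-ol
Product: 5 4,4-dimethylhex-5-enal
Conditions: Dess–Martin periodinane, NaHCO3, CH2Cl2, rt
Reagents that add atoms: none
Why: Dess–Martin oxidation of a primary alcohol stops at the aldehyde and leaves the alkene untouched.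

**Step 4**
Reactants: 6 tert-butyldimethyl(prop-2-yn-1-yloxy)silane; 7 acrolein
Product: 9 rac-6-[(tert-butyldimethylsilyl)oxy]hex-1-en-4-yn-3-ol, via lithium acetylide 8 (not isolated)
Conditions: n-BuLi, THF, −78 °C; then 7; H2O
Reagents that add atoms: n-butyllithium, [Li]CCCC (lithium only in 8)
Why: 1,2-Addition of a lithium acetylide to an enal is fast at low temperature and joins C9/C10/C20 to C11/C12; the racemate is resolved in step 5.

**Step 5**
Reactants: 9 rac-6-[(tert-butyldimethylsilyl)oxy]hex-1-en-4-yn-3-ol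
Product: 10 (S)-6-[(tert-butyldimethylsilyl)oxy]hex-1-en-4-yn-3-ol
Conditions: Ti(OiPr)4, L-(+)-DIPT, t-BuOOH (0.6 equiv), 4 Å MS, CH2Cl2, −20 °C
Reagents that add atoms: none
Why: In the Sharpless kinetic resolution of a 1-alken-3-ol with L-(+)-DIPT the R enantiomer is epoxidised faster, so the S carbinol that becomes C11 is recovered.

**Step 6**
Reactants: 10 (S)-6-[(tert-butyldimethylsilyl)oxy]hex-1-en-4-yn-3-ol
Product: 12 (3S,4Z)-6-[(tert-butyldimethylsilyl)oxy]-5-iodohexa-1,4-dien-3-ol, via cyclic alkenylalanate 11 (not isolated)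
Conditions: NaAlH2(OCH2CH2OMe)2, Et2O, 0 °C; then I2, −78 °C
Reagents that add atoms: iodine, II; sodium bis(2-methoxyethoxy)aluminium hydride, [Na+].[AlH2-](OCCOC)OCCOC (metal and alkoxide only in 11)
Why: Hydroxyl-directed trans-hydroalumination of a propargylic alcohol puts aluminium on the distal alkyne carbon C10, and iodinolysis with retention fixes the Z geometry; low temperature suppresses loss of the β-silyloxy group.

**Step 7**
Reactants: 12 (3S,4Z)-6-[(tert-butyldimethylsilyl)oxy]-5-iodohexa-1,4-dien-3-ol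
Product: 13 (3S,4Z)-3,6-bis[(tert-butyldimethylsilyl)oxy]-5-iodohexa-1,4-diene
Conditions: TBSCl, imidazole, DMF, rt
Reagents that add atoms: tert-butyldimethylsilyl chloride, CC(C)(C)[Si](C)(C)Cl
Why: Standard silylation protects the C11 hydroxyl until the last step.

**Step 8**
Reactants: 13 (3S,4Z)-3,6-bis[(tert-butyldimethylsilyl)oxy]-5-iodohexa-1,4-diene; 5 4,4-dimethylhex-5-enal
Product: 16 (3S,4Z,6S)-3-[(tert-butyldimethylsilyl)oxy]-5-{[(tert-butyldimethylsilyl)oxy]methyl}-9,9-dimethylundeca-1,4,10-trien-6-ol, via alkenyllithium 14 (not isolated), via alkenylzinc bromide 15 (not isolated)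
Conditions: t-BuLi (2 equiv), Et2O, −78 °C; ZnBr2; N,N,N′,N′-tetraethylethylenediamine, (+)-MIB (10 mol %), then 5, hexanes/Et2O, 0 °C
Reagents that add atoms: tert-butyllithium, [Li]C(C)(C)C (lithium only in 14); zinc bromide, [Zn+2].[Br-].[Br-] (zinc and bromine only in 15)
Why: In this amino-alcohol-catalysed asymmetric alkenylzinc addition to an aliphatic aldehyde, the (+)-MIB enantiomer delivers the alkenyl group to the Re face and should give the 6S carbinol, a temporary centre that steers step 10.

**Step 9**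
Reactants: 16 the (3S,4Z,6S)-trienol; 17 pent-4-enoic acid
Product: 18 (3S,4Z,6S)-3-[(tert-butyldimethylsilyl)oxy]-5-{[(tert-butyldimethylsilyl)oxy]methyl}-9,9-dimethylundeca-1,4,10-trien-6-yl pent-4-enoate
Conditions: DCC, DMAP, CH2Cl2, 0 °C to rt
Reagents that add atoms: none
Why: Steglich esterification attaches C7, C8, C14 and C13 without touching the stereocentres.

**Step 10**
Reactants: 18 the pent-4-enoate
Product: 21 (3R,4Z)-2-allyl-3-[(1S)-1-(tert-butyldimethylsilyloxy)allyl]-4-[(tert-butyldimethylsilyloxy)methyl]-8,8-dimethyldeca-4,9-dienoic acid (C2 epimers), via silyl ketene acetal 19 (not isolated), via trimethylsilyl ester 20 (not isolated)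
Conditions: LDA, TMSCl, Et3N, THF, −78 °C to 60 °C; then aq. citric acid
Reagents that add atoms: chlorotrimethylsilane, C[Si](C)(C)Cl (silicon only in 19 and 20)
Why: The Ireland–Claisen rearrangement through a chair with the C2 chain equatorial on the carbinol carbon forms the C8–C9 bond suprafacially, so the 6S centre is transferred to C9 (R) and the new C10=C1 alkene has the chain cis to C20 (Z).

**Step 11**
Reactants: 21 the dienoic acid
Product: 23 (4R,5Z)-3-allyl-4-[(1S)-1-(tert-butyldimethylsilyloxy)allyl]-5-(4,4-dimethylhex-5-en-1-ylidene)tetrahydro-2H-pyran-2-one (C3 epimers), via hydroxy acid 22 (not isolated)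
Conditions: HF·pyridine, pyridine, THF, 0 °C; then EDC·HCl, DMAP, CH2Cl2, rt
Reagents that add atoms: none
Why: The primary allylic silyl ether is cleaved faster than the secondary one, and carbodiimide lactonisation of the δ-hydroxy acid closes the lactone ring, which then acts as the template for C8.

**Step 12**
Reactants: 23 the monocyclic lactone
Product: 24 (4Z,4aR,5S)-5-(tert-butyldimethylsilyloxy)-4-(4,4-dimethylhex-5-en-1-ylidene)-3,4,4a,5,8,8a-hexahydro-1H-isochromen-1-one (C8a epimers)
Conditions: second-generation Grubbs catalyst (5 mol %), CH2Cl2 (2 mM), reflux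
Reagents that add atoms: none
Why: Ring-closing metathesis of the allyl group with the vinyl carbinol closes ring C as the C12=C13 cyclohexene; the trisubstituted alkene and the neopentyl vinyl group are too hindered to compete.

**Step 13**
Reactants: 24 the bicyclic lactone
Product: 25 C1/C10 spiro-oxirane of 24: oxygen added syn to the Z alkene, oxirane CH (C1) S, bearing the 3,3-dimethylpent-4-en-1-yl chain cis to C20
Conditions: 1,2:4,5-di-O-isopropylidene-β-L-erythro-2,3-hexodiulo-2,6-pyranose (30 mol %), Oxone, K2CO3, Bu4NHSO4, MeCN/dimethoxymethane/aq. borate buffer, 0 °C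
Reagents that add atoms: potassium peroxymonosulfate, [K+].OOS(=O)(=O)[O-]
Why: The Shi epoxidation is selective for trisubstituted over cis-disubstituted and terminal alkenes, and the spiro transition state of the L-series ketone should deliver oxygen to the face that makes C1 S; the C10 configuration is erased in step 19.

**Step 14**
Reactants: 26 ethyl vinyl ether; 27 benzeneselenenyl chloride
Product: 29 (phenylselanyl)acetaldehyde, via chloro ether 28 (not isolated)
Conditions: CH2Cl2, −78 °C; then aq. NaHCO3, rt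
Reagents that add atoms: water, O
Why: Electrophilic selenenylation of an enol ether followed by hydrolysis of the α-chloro ether gives the two-carbon C15/C16 unit that carries a radical precursor.

**Step 15**
Reactants: 25 the spiro-oxirane lactone; 29 (phenylselanyl)acetaldehyde
Product: 32 cis-fused lactone with quaternary C8 bearing CH(OSiEt3)CH2SePh on the face of H9 (C15 epimers), via lithium enolate 30 (not isolated), via lithium aldolate 31 (not isolated)
Conditions: LDA, THF, −78 °C; 29; then Et3SiCl, DMAP, −78 to −20 °C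
Reagents that add atoms: chlorotriethylsilane, CC[Si](Cl)(CC)CC; lithium diisopropylamide, [Li]N(C(C)C)C(C)C (lithium only in 30 and 31)
Why: The aldol addition of the ring-fusion lactone enolate should occur on the convex face syn to H9, as in angular alkylation of fused enolates, which puts C15 trans to C10; silylation of the aldolate blocks retro-aldol cleavage.

**Step 16**
Reactants: 32 the selenide
Product: 33 tricyclic lactone with the bicyclo[3.2.1]octane in place (C8, C9, C11, C13 as in the target; 11-OTBS, 15-OTES, C1/C10 oxirane, vinyl-terminated chain)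
Conditions: Bu3SnH (syringe pump), AIBN, benzene, 80 °C
Reagents that add atoms: none
Why: In this 5-exo-trig radical cyclisation the primary C16 radical, held on the H9 face, can reach only that face of C13, so ring D closes with C13 fixed by the bridge; the oxirane has already removed the only competing alkene near C16.

**Step 17**
Reactants: 33 the tricyclic vinyl compound
Product: 35 the corresponding C5 aldehyde (2,2-dimethyl-4-substituted butanal terminus), via ozonide 34 (not isolated)
Conditions: O3, CH2Cl2, −78 °C; then PPh3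
Reagents that add atoms: ozone, [O-][O+]=O
Why: Ozonolysis of the only remaining alkene unmasks a non-enolisable aldehyde; oxirane, lactone and silyl ethers are inert.

**Step 18**
Reactants: 35 the aldehyde
Product: 36 the (E)-enone, chain terminus C4(CH3)2–CH=CH–C(O)CH3
Conditions: (MeO)2P(O)CH2C(O)CH3, LiCl, iPr2NEt, MeCN, rt
Reagents that add atoms: dimethyl (2-oxopropyl)phosphonate, COP(=O)(OC)CC(C)=O
Why: Horner–Wadsworth–Emmons olefination under Masamune–Roush conditions gives the E enone without harming the oxirane, and brings in C6 together with the carbons of the future C6 acetate.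

**Step 19**
Reactants: 36 the oxirane enone
Product: 37 tetracyclic spiro lactone with ring A closed: 1α-OH (1S), spiro C10 and C5 as in the target, C5–CH2C(O)CH3, 11-OTBS, 15-OTES
Conditions: Cp2TiCl2 (20 mol %), Mn dust, 2,4,6-collidine·HCl, THF, rt
Reagents that add atoms: none
Why: Cp2TiCl, the trivalent titanium species made from Cp2TiCl2 and Mn, binds the oxirane oxygen and cleaves the C10–O bond homolytically to the tertiary β-titanoxy radical at C10, which adds to C5, the β-carbon of the enone; a second trivalent titanium reduces the resulting α-keto radical to a titanium enolate, and collidinium chloride protonates the enolate and the C1 alkoxide and returns Cp2TiCl2. The closest known reaction type is the RajanBabu–Nugent reductive epoxide opening, run catalytically, with intramolecular Giese addition to an α,β-unsaturated carbonyl acceptor. Ring A closes in the 6-exo-trig mode through a chair in which C9, the C1 titanoxy group and the oxobutenyl arm are equatorial and C20 is axial. C10 is set by approach of C5 to the planar radical from the open face that carries H9, because the other face lies under ring C; C1 is not touched and keeps the S configuration from step 13; C5 is set by the equatorial acceptor arm, which places C6 cis to C20 and to the C1 oxygen. The step needs oxirane opening toward C10 and not C1 (tertiary versus secondary radical), 6-exo and not 7-endo closure (polarity match of the nucleophilic radical with the enone β-carbon, helped by the gem-dimethyl group at C4), and epoxide opening faster than enone reduction (aliphatic enones react only slowly with Cp2TiCl); lactone and silyl ethers are inert.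

**Step 20**
Reactants: 37 the C1 alcohol
Product: 38 the 1α-acetate
Conditions: Ac2O, DMAP, Et3N, CH2Cl2, rt to 40 °C
Reagents that add atoms: acetic anhydride, CC(=O)OC(C)=O
Why: DMAP-catalysed acetylation of the only free hydroxyl, which is equatorial although neopentyl, installs the first acetate with retention.

**Step 21**
Reactants: 38 the methyl ketone
Product: 39 the 1α,6-diacetate (11-OTBS, 15-OTES)
Conditions: (CF3CO)2O, urea·H2O2, Na2HPO4, CH2Cl2, 0 °C
Reagents that add atoms: trifluoroperacetic acid, OOC(=O)C(F)(F)F (made from urea–hydrogen peroxide, NC(N)=O.OO, and trifluoroacetic anhydride)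
Why: In the Baeyer–Villiger oxidation of the only ketone present the primary alkyl group C6 migrates in preference to methyl, so the activating acetyl group becomes the C6 acetate; the buffer protects the silyl ethers.

**Step 22**
Reactants: 39 the bis-silyl ether
Product: 40 the C15 alcohol (11-OTBS retained)
Conditions: PPTS, MeOH/CH2Cl2, 0 °C to rt
Reagents that add atoms: none
Why: Mild acid methanolysis distinguishes the triethylsilyl from the tert-butyldimethylsilyl ether and leaves the acetates and the lactone intact.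

**Step 23**
Reactants: 40 the C15 alcohol
Product: 41 the C15 ketone (β-keto lactone)
Conditions: Dess–Martin periodinane, NaHCO3, CH2Cl2, rt
Reagents that add atoms: none
Why: Neutral Dess–Martin oxidation converts both C15 epimers into one ketone without risk to the non-enolisable β-keto lactone.

**Step 24**
Reactants: 41 the C15 ketone
Product: 43 11-O-TBS rabdosin B, via Mannich base 42 (not isolated)
Conditions: CH2(NMe2)2, Ac2O, DMF, 95 °C
Reagents that add atoms: bis(dimethylamino)methane, CN(C)CN(C)C
Why: Mannich α-methylenation works because C16 is the only enolisable position next to C15 (C8 is quaternary), and loss of dimethylamine can only give the exocyclic C16=C17 alkene because C13 is a bridgehead.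

**Step 25**
Reactants: 43 11-O-TBS rabdosin B
Product: 44 rabdosin B
Conditions: HF·pyridine, MeCN, 0 °C to rt
Reagents that add atoms: none
Why: Fluoride-mediated desilylation under weakly acidic conditions frees the 11β-hydroxyl without touching the acetates, the lactone or the enone.

**Compound list**
1 | 2,2-dimethylpent-4-enal | C=CCC(C)(C)C=O | starting material
2 | 3,3-dimethylhexa-1,5-diene | C=CCC(C)(C)C=C | intermediate
3 | (4,4-dimethylhex-5-en-1-yl)bis(3-methylbutan-2-yl)borane | C=CC(C)(C)CCCB(C(C)C(C)C)C(C)C(C)C | intermediate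
4 | 4,4-dimethylhex-5-en-1-ol | C=CC(C)(C)CCCO | intermediate
5 | 4,4-dimethylhex-5-enal | C=CC(C)(C)CCC=O | intermediate
6 | tert-butyldimethyl(prop-2-yn-1-yloxy)silane | C#CCO[Si](C)(C)C(C)(C)C | starting material
7 | acrolein | C=CC=O | starting material
8 | lithium acetylide of 6 | [Li]C#CCO[Si](C)(C)C(C)(C)C | intermediate
9 | rac-6-(TBSO)hex-1-en-4-yn-3-ol | C=CC(O)C#CCO[Si](C)(C)C(C)(C)C | intermediate
10 | (S)-6-(TBSO)hex-1-en-4-yn-3-ol | C=C[C@H](O)C#CCO[Si](C)(C)C(C)(C)C | intermediate
11 | sodium cyclic alkenylalanate | [Na+].C=C[C@H]1C=C(CO[Si](C)(C)C(C)(C)C)[Al-](OCCOC)(OCCOC)O1 | intermediate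
12 | (3S,4Z)-6-(TBSO)-5-iodohexa-1,4-dien-3-ol | C=C[C@H](O)/C=C(/CO[Si](C)(C)C(C)(C)C)I | intermediate
13 | (3S,4Z)-3,6-bis(TBSO)-5-iodohexa-1,4-diene | C=C[C@H](O[Si](C)(C)C(C)(C)C)/C=C(/CO[Si](C)(C)C(C)(C)C)I | intermediate
14 | alkenyllithium from 13 | C=C[C@H](O[Si](C)(C)C(C)(C)C)/C=C(/CO[Si](C)(C)C(C)(C)C)[Li] | intermediate
15 | alkenylzinc bromide from 14 | C=C[C@H](O[Si](C)(C)C(C)(C)C)/C=C(/CO[Si](C)(C)C(C)(C)C)[Zn]Br | intermediate
16 | (3S,4Z,6S)-trienol | C=C[C@H](O[Si](C)(C)C(C)(C)C)/C=C(/CO[Si](C)(C)C(C)(C)C)[C@@H](O)CCC(C)(C)C=C | intermediate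
17 | pent-4-enoic acid | C=CCCC(=O)O | starting material
18 | pent-4-enoate of 16 | C=C[C@H](O[Si](C)(C)C(C)(C)C)/C=C(/CO[Si](C)(C)C(C)(C)C)[C@@H](OC(=O)CCC=C)CCC(C)(C)C=C | intermediate
19 | trimethylsilyl ketene acetal of 18 | C=C[C@H](O[Si](C)(C)C(C)(C)C)/C=C(/CO[Si](C)(C)C(C)(C)C)[C@@H](OC(O[Si](C)(C)C)=CCC=C)CCC(C)(C)C=C | intermediate
20 | trimethylsilyl ester of 21 | C[Si](C)(C)OC(=O)C(CC=C)[C@@H]([C@@H](O[Si](C)(C)C(C)(C)C)C=C)/C(CO[Si](C)(C)C(C)(C)C)=C/CCC(C)(C)C=C | intermediate
21 | (3R,4Z)-dienoic acid (C2 epimers) | OC(=O)C(CC=C)[C@@H]([C@@H](O[Si](C)(C)C(C)(C)C)C=C)/C(CO[Si](C)(C)C(C)(C)C)=C/CCC(C)(C)C=C | intermediate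
22 | δ-hydroxy acid | OC(=O)C(CC=C)[C@@H]([C@@H](O[Si](C)(C)C(C)(C)C)C=C)/C(CO)=C/CCC(C)(C)C=C | intermediate
23 | monocyclic δ-lactone | O=C1OC/C(=C\CCC(C)(C)C=C)[C@H]([C@@H](O[Si](C)(C)C(C)(C)C)C=C)C1CC=C | intermediate
24 | bicyclic lactone (ring C closed) | O=C1OC/C(=C\CCC(C)(C)C=C)[C@@H]2[C@@H](O[Si](C)(C)C(C)(C)C)C=CCC12 | intermediate
25 | C1/C10 spiro-oxirane | O=C1OC[C@]3(O[C@H]3CCC(C)(C)C=C)[C@@H]2[C@@H](O[Si](C)(C)C(C)(C)C)C=CCC12 | intermediate
26 | ethyl vinyl ether | C=COCC | starting material
27 | benzeneselenenyl chloride | Cl[Se]c1ccccc1 | starting material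
28 | 1-chloro-1-ethoxy-2-(phenylselanyl)ethane | CCOC(Cl)C[Se]c1ccccc1 | intermediate
29 | (phenylselanyl)acetaldehyde | O=CC[Se]c1ccccc1 | intermediate
30 | lithium enolate of 25 | [Li]OC1=C2CC=C[C@H](O[Si](C)(C)C(C)(C)C)[C@H]2[C@]3(CO1)O[C@H]3CCC(C)(C)C=C | intermediate
31 | lithium aldolate | O=C1OC[C@]3(O[C@H]3CCC(C)(C)C=C)[C@@H]2[C@@H](O[Si](C)(C)C(C)(C)C)C=CC[C@]12C(O[Li])C[Se]c1ccccc1 | intermediate
32 | C8-quaternary selenide, 15-OTES | O=C1OC[C@]3(O[C@H]3CCC(C)(C)C=C)[C@@H]2[C@@H](O[Si](C)(C)C(C)(C)C)C=CC[C@]12C(O[Si](CC)(CC)CC)C[Se]c1ccccc1 | intermediate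
33 | tricyclic lactone (ring D closed) | C1C(O[Si](CC)(CC)CC)[C@]23C[C@H]1C[C@H](O[Si](C)(C)C(C)(C)C)[C@H]2[C@]4(COC3=O)O[C@H]4CCC(C)(C)C=C | intermediate
34 | ozonide of 33 | C1C(O[Si](CC)(CC)CC)[C@]23C[C@H]1C[C@H](O[Si](C)(C)C(C)(C)C)[C@H]2[C@]4(COC3=O)O[C@H]4CCC(C)(C)C5OCOO5 | intermediate
35 | C5 aldehyde | C1C(O[Si](CC)(CC)CC)[C@]23C[C@H]1C[C@H](O[Si](C)(C)C(C)(C)C)[C@H]2[C@]4(COC3=O)O[C@H]4CCC(C)(C)C=O | intermediate
36 | oxirane (E)-enone | C1C(O[Si](CC)(CC)CC)[C@]23C[C@H]1C[C@H](O[Si](C)(C)C(C)(C)C)[C@H]2[C@]4(COC3=O)O[C@H]4CCC(C)(C)/C=C/C(C)=O | intermediate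
37 | tetracyclic C1 alcohol, methyl ketone | C1C(O[Si](CC)(CC)CC)[C@]23C[C@H]1C[C@H](O[Si](C)(C)C(C)(C)C)[C@H]2[C@]1(COC3=O)[C@@H](O)CCC(C)(C)[C@H]1CC(C)=O | intermediate
38 | 1α-acetate, methyl ketone | C1C(O[Si](CC)(CC)CC)[C@]23C[C@H]1C[C@H](O[Si](C)(C)C(C)(C)C)[C@H]2[C@]1(COC3=O)[C@@H](OC(C)=O)CCC(C)(C)[C@H]1CC(C)=O | intermediate
39 | 1α,6-diacetate, 11-OTBS, 15-OTES | C1C(O[Si](CC)(CC)CC)[C@]23C[C@H]1C[C@H](O[Si](C)(C)C(C)(C)C)[C@H]2[C@]1(COC3=O)[C@@H](OC(C)=O)CCC(C)(C)[C@H]1COC(C)=O | intermediate
40 | C15 alcohol | C1C(O)[C@]23C[C@H]1C[C@H](O[Si](C)(C)C(C)(C)C)[C@H]2[C@]1(COC3=O)[C@@H](OC(C)=O)CCC(C)(C)[C@H]1COC(C)=O | intermediate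
41 | C15 ketone | C1C(=O)[C@]23C[C@H]1C[C@H](O[Si](C)(C)C(C)(C)C)[C@H]2[C@]1(COC3=O)[C@@H](OC(C)=O)CCC(C)(C)[C@H]1COC(C)=O | intermediate
42 | C16 Mannich base | CN(C)CC1C(=O)[C@]23C[C@H]1C[C@H](O[Si](C)(C)C(C)(C)C)[C@H]2[C@]1(COC3=O)[C@@H](OC(C)=O)CCC(C)(C)[C@H]1COC(C)=O | intermediate
43 | 11-O-TBS rabdosin B | C=C1C(=O)[C@]23C[C@H]1C[C@H](O[Si](C)(C)C(C)(C)C)[C@H]2[C@]1(COC3=O)[C@@H](OC(C)=O)CCC(C)(C)[C@H]1COC(C)=O | intermediate
44 | rabdosin B | C=C1C(=O)[C@]23C[C@H]1C[C@H](O)[C@H]2[C@]1(COC3=O)[C@@H](OC(C)=O)CCC(C)(C)[C@H]1COC(C)=O | target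

**Step count**
Total step count: 25. Longest linear sequence: 21 steps (6/7 → 44: steps 4–13 and 15–25).

**Steps most likely to fail**

Step 19. The enone may be reduced by trivalent titanium. The hindered tertiary radical may also be lost by disproportionation or hydrogen abstraction before the ring closes. Fallback: radical generation is separated from titanium. Setting out from 36, MgBr2·OEt2 in Et2O at −20 °C opens the oxirane at the tertiary carbon to the C10 bromohydrin F1. Bromine abstraction with Bu3SnH and Et3B/air in toluene at rt then drives the same Giese ring closure under tin hydride conditions. This path returns to the route at 37.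

Step 15. The aldolate may revert on warming, the enolate may attack the neighbouring oxirane, or the crowded enolate may fail to add to an enolisable aldehyde. Fallback: the side chain is built from the smallest electrophile. Setting out from 25, LDA and then monomeric formaldehyde give the C8 hydroxymethyl lactone F2. Dess–Martin oxidation gives the C15 aldehyde F3. PhSeCH2Li (from (PhSe)2CH2 and n-BuLi, −78 °C) adds to give the selenide alcohol F4. Silylation with Et3SiCl and imidazole returns to the route at 32.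

Step 13. The substrate may override the catalyst and give poor facial selectivity, and the lactone may hydrolyse in the basic buffer. Fallback: oxygen is delivered through the free C20 allylic alcohol before lactonisation. Setting out from 21, TMSCHN2 gives the methyl ester F5 and HF·pyridine gives the allylic alcohol F6. Sharpless asymmetric epoxidation (Ti(OiPr)4, D-(−)-DET, t-BuOOH, −20 °C) gives the epoxy alcohol F7. Bu2SnO-catalysed lactonisation in toluene at 80 °C gives the monocyclic epoxy lactone F8. Ring-closing metathesis with the second-generation Grubbs catalyst returns to the route at 25.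

**Further compounds**
F1 | step 19 | C10 bromohydrin of 36 | C1C(O[Si](CC)(CC)CC)[C@]23C[C@H]1C[C@H](O[Si](C)(C)C(C)(C)C)[C@H]2[C@](Br)(COC3=O)[C@@H](O)CCC(C)(C)/C=C/C(C)=O
F2 | step 15 | C8 hydroxymethyl lactone | O=C1OC[C@]3(O[C@H]3CCC(C)(C)C=C)[C@@H]2[C@@H](O[Si](C)(C)C(C)(C)C)C=CC[C@]12CO
F3 | step 15 | C15 aldehyde | O=C1OC[C@]3(O[C@H]3CCC(C)(C)C=C)[C@@H]2[C@@H](O[Si](C)(C)C(C)(C)C)C=CC[C@]12C=O
F4 | step 15 | selenide alcohol (C15 epimers) | O=C1OC[C@]3(O[C@H]3CCC(C)(C)C=C)[C@@H]2[C@@H](O[Si](C)(C)C(C)(C)C)C=CC[C@]12C(O)C[Se]c1ccccc1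
F5 | step 13 | methyl ester of 21 | COC(=O)C(CC=C)[C@@H]([C@@H](O[Si](C)(C)C(C)(C)C)C=C)/C(CO[Si](C)(C)C(C)(C)C)=C/CCC(C)(C)C=C
F6 | step 13 | allylic alcohol methyl ester | COC(=O)C(CC=C)[C@@H]([C@@H](O[Si](C)(C)C(C)(C)C)C=C)/C(CO)=C/CCC(C)(C)C=C
F7 | step 13 | epoxy alcohol methyl ester | COC(=O)C(CC=C)[C@@H]([C@@H](O[Si](C)(C)C(C)(C)C)C=C)[C@]1(CO)O[C@H]1CCC(C)(C)C=C
F8 | step 13 | monocyclic epoxy lactone | O=C1OC[C@]3(O[C@H]3CCC(C)(C)C=C)[C@H]([C@@H](O[Si](C)(C)C(C)(C)C)C=C)C1CC=C
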